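The flask is read at 30 h, after its feed has ended, so the question is how much partner the starting material has met by then.

| setting | elm | alder | flask |
|---|---|---|---|
| starting material | 0.80 M | 0.40 M | 0.80 M |
| partner | 0.80 M (fed, over 4.0 h) | 1.6 M (fed, over 4.0 h) | 1.60 M (fed, over 4.0 h) |
| remark | run made earlier; the fed solution adds 1.0 times the starting volume | run made earlier; the fed solution adds 1.0 times the starting volume | the fed solution adds 1.0 times the starting volume |
| time |  |  | 30 h |

| run | time / h | starting material / % | intermediate C / % |
|---|---|---|---|
| elm | 3.00 | 96 | 2 |
| elm | 5.00 | 97 | 0 |
| elm | 8.00 | 99 | 0 |
| elm | 12.0 | 93 | 5 |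
| elm | 20.0 | 92 | 0 |
| elm | 40.0 | 88 | 3 |
| alder | 3.00 | 99 | 1 |
| alder | 5.00 | 98 | 2 |
| alder | 10.0 | 92 | 0 |
| alder | 20.0 | 88 | 2 |
| alder | 40.0 | 82 | 5 |

(each reading ± 2 percentage points)

- every charge counts on the volume at the start, and the solution that is fed holds the whole dose

1. the starting material in the flask at 30 h, as a percentage of the starting material charged
2. the intermediate C in the flask at 30 h, as a percentage of the starting material charged
3. the intermediate A in the flask at 30 h, as a percentage of the starting material charged

Let f be the fraction of the starting material left, and suppose it falls in proportion to f and to the partner concentration, a pseudo-first-order picture. Then ln f falls as the partner charge times an effective time, the clock weighted by the partner concentration over its charge, integrated in closed form. After the feed the doubled volume holds the partner at its charge divided by 2, so the clock divided by 2 is a first estimate. But during the feed the partner stands lower, and its rising concentration in the growing volume integrates to 1.23 h of effective time, not 2.00 h. The correction is kept: elm and alder have 19.2 h at 40.0 h.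

Elm then gives 0.00831 /M/h and alder 0.00645 /M/h. These differ, but elm's loss of 12.0 % is read with a scatter of 2 percentage points, so the two are pooled into the loss constant, the fall of ln f per partner charge and effective time, 0.00707 /M/h.

The partner does fall, though. If each starting material lost takes one partner, elm's partner has lost 12.0 % of its charge and alder's 4.50 %, so the pooled constant, read from these two runs, already holds some of that shortfall.

The flask has 14.2 h of effective time, and its partner charge times this lies between the elm and alder values. My reckoning leaves f = 85.1 %. If intermediate C in the flask is taken at elm's last reading of 3 %, and the remainder is taken to stand as intermediate A, that intermediate comes out at 11.9 %.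

The forecast, holding that “the fractional loss follows partner concentration”, gives 84 % starting material, 3 % intermediate C and 8 % intermediate A, which is less intermediate A than my 11.9 %.

The flask gives 84.4 % starting material, 3.06 % intermediate C and 11.9 % intermediate A.

    intermediate A ⇌ intermediate C (K = 0.820, k = 5.29 × 10⁻⁶ /s)
    intermediate D ⇌ target (K = 1.37, k = 2.92 × 10⁻⁷ /s)
    intermediate B → intermediate D (k = 2.81 × 10⁻⁶ /s)
    starting material + target → side product (k = 5.33 × 10⁻⁶ /M/s)
    starting material + partner ⇌ intermediate A (K = 0.850 /M, k = 2.47 × 10⁻⁶ /M/s)
    partner + intermediate A → intermediate B (k = 1.14 × 10⁻⁶ /M/s)
    starting material + target ⇌ idle adduct, settled at all times (K = 0.322 /M)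

At that time 92 % of the partner charge is left in the flask. The 84.4 % of starting material in the flask gives a constant of 0.00747 /M/h, beside the pooled 0.00707 /M/h. A neighbouring flask with 0.64 M of partner has the same effective time, so the pooled constant leaves it 93.8 % of its starting material, and that flask holds 93.4 %.

All runs come from a simulation with made-up constants, noise included.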